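**Retrosynthetic overview**
1. Feature: the three sp3 carbons of the dihydropyran ring (ring C) form one contiguous chain: C4 (ring A aryl and isobutyl), C3 (isopropyl) and C2 (ring B aryl, O1). C3 with its isopropyl group is the oxygen-bearing carbon of isobutanol and C2 is a single carbon, so the triad can be grown on boron from a C4 benzylic boronate.
2. Sideroxylonal C ⇒ (BCl3; fourfold Rieche formylation at C6, C8, C3', C5') pentamethyl ether chroman ⇒ (O1–C2 closure, the only ring formation; rings A and B are bought as arenes) C2 carbinol ⇒ C2 aldehyde + 2,4,6-trimethoxyphenyllithium.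
3. C2 aldehyde ⇒ primary boronate ⇒ (C2–C3 from chloromethyllithium, C3–C4 from sparteine-ligated lithiated isobutyl carbamate, two 1,2-metallate shifts in one flask) (S)-benzylic boronate of ring A.
4. Benzylic boronate ⇒ (LCuH-catalysed asymmetric hydroboration) (E)-β-isopropylstyrene ⇒ (Julia–Kocienski olefination) MOM ether of 2-hydroxy-4,6-dimethoxybenzaldehyde.
5. Stereocontrol: C4 by catalyst, C3 by reagent, C2 by substrate (closure anti to the isopropyl group gives the all-trans ring C).

Key step: step 7

Assumption: the sense of induction in step 5 is taken from simple (E)-β-alkylstyrenes, where the (R)-bisphosphine leads to the (S)-benzylic boronate; if the 2,6-dioxygenated ring reverses it, the (S)-ligand is used and nothing else changes.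

Step 1
Reactants: 1 2-hydroxy-4,6-dimethoxybenzaldehyde
Product: 2 2-(methoxymethoxy)-4,6-dimethoxybenzaldehyde
Conditions: MOMCl, iPr2NEt, CH2Cl2, 0 °C → rt
Reagents that add atoms: chloromethyl methyl ether, COCCl
Why: O-alkylation of the hydrogen-bonded phenol with an α-chloro ether (MOM protection) is fast with an amine base, leaves the aldehyde untouched and creates no stereocenter.

Step 2
Reactants: 3 1-phenyl-1H-tetrazole-5-thiol; 4 1-bromo-2-methylpropane
Product: 5 5-[(2-methylpropyl)sulfanyl]-1-phenyl-1H-tetrazole
Conditions: K2CO3, DMF, 60 °C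
Reagents that add atoms: none
Why: SN2 S-alkylation by the soft tetrazolethiolate copes with the β-branched primary bromide.

Step 3
Reactants: 5 5-[(2-methylpropyl)sulfanyl]-1-phenyl-1H-tetrazole
Product: 6 5-[(2-methylpropyl)sulfonyl]-1-phenyl-1H-tetrazole
Conditions: 30% aq H2O2, (NH4)6Mo7O24·4H2O (cat.), EtOH, 0 °C → rt
Reagents that add atoms: hydrogen peroxide, OO
Why: molybdate-catalysed peroxide oxidation takes the sulfide through the sulfoxide to the sulfone, and the tetrazole is inert to it.

Step 4
Reactants: 6 5-[(2-methylpropyl)sulfonyl]-1-phenyl-1H-tetrazole; 2 2-(methoxymethoxy)-4,6-dimethoxybenzaldehyde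
Product: 7 1-(methoxymethoxy)-3,5-dimethoxy-2-[(1E)-3-methylbut-1-en-1-yl]benzene
Conditions: KN(SiMe3)2, DME, −60 °C; then 2, −60 °C → rt; H2O
Reagents that add atoms: none
Why: Julia–Kocienski olefination (addition, Smiles rearrangement, loss of SO2 and tetrazololate) should favour the E alkene with an aromatic aldehyde and a potassium counter-ion, and E is also much the less strained isomer beside the 2,6-disubstituted ring; a plain unstabilised ylide would give mostly Z, which is unsuited to step 5.

Step 5
Reactants: 7 1-(methoxymethoxy)-3,5-dimethoxy-2-[(1E)-3-methylbut-1-en-1-yl]benzene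
Product: 8 2-{(1S)-1-[2-(methoxymethoxy)-4,6-dimethoxyphenyl]-3-methylbutyl}-4,4,5,5-tetramethyl-1,3,2-dioxaborolane
Conditions: CuCl (5 mol %), NaOtBu (10 mol %), (R)-DTBM-SEGPHOS (5.5 mol %), HBpin (1.5 equiv), toluene, rt → 40 °C
Reagents that add atoms: pinacolborane, [H]B1OC(C)(C)C(C)(C)O1
Why: in this copper-hydride-catalysed hydroboration of a β-alkylstyrene the ligated LCuH adds syn with copper at the benzylic carbon, σ-bond metathesis with pinacolborane replaces copper by boron with retention, and the chiral bisphosphine chooses the alkene face and so sets C4 (S in 8, R in the target after boron is exchanged for carbon).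

Step 6
Reactants: 9 2-methylpropan-1-ol
Product: 10 2-methylpropyl N,N-diisopropylcarbamate
Conditions: iPr2NC(O)Cl, Et3N, CH2Cl2, reflux
Reagents that add atoms: N,N-diisopropylcarbamoyl chloride, CC(C)N(C(C)C)C(=O)Cl
Why: simple O-acylation of a primary alcohol by a carbamoyl chloride installs the directing and leaving group needed for the carbenoid.

Step 7
Reactants: 8 2-{(1S)-1-[2-(methoxymethoxy)-4,6-dimethoxyphenyl]-3-methylbutyl}-4,4,5,5-tetramethyl-1,3,2-dioxaborolane; 10 2-methylpropyl N,N-diisopropylcarbamate; 11 chloroiodomethane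
Product: 17 2-{(2R,3R)-3-[2-(methoxymethoxy)-4,6-dimethoxyphenyl]-5-methyl-2-(propan-2-yl)hexyl}-4,4,5,5-tetramethyl-1,3,2-dioxaborolane, via lithiated carbamate 12 (not isolated), via first boronate complex 13 (not isolated), via secondary boronate 14 (not isolated), via chloromethyllithium 15 (not isolated), via second boronate complex 16 (not isolated)
Conditions: 10 (1.4 equiv), (−)-sparteine (1.4 equiv), sBuLi (1.3 equiv), Et2O, −78 °C, 5 h; 8 (1.0 equiv), −78 °C, 2 h, then reflux, 16 h; same flask: THF, 11 (3 equiv), nBuLi (2.5 equiv), −78 °C → rt; H2O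
Reagents that add atoms: none
Why: sBuLi/(−)-sparteine removes the pro-S proton of 10, and the configurationally stable (S)-carbenoid 12 attacks the vacant boron orbital of 8 with retention to give complex 13; on warming, the benzylic C4 moves from boron to the carbenoid carbon anti-periplanar to the departing carbamate, which forms C3–C4 with retention at C4 and inversion at C3 and gives (3R,4R)-14. Chloromethyllithium 15, generated by I/Li exchange in the presence of 14, then forms complex 16, in which C3 migrates with retention and expels chloride, which forms C2–C3 and gives 17. The closest known reactions are lithiation–borylation of secondary and benzylic pinacol boronates with sparteine-ligated lithiated primary carbamates and the Matteson one-carbon homologation, which can be run back to back without isolation; no ring is closed here. C3 is the only new stereocenter and is fixed by the reagent (sparteine-defined carbenoid plus two stereospecific shifts), so the anti C3/C4 relationship follows from pairing (S)-8 with (S)-12 and does not rest on substrate bias. The step needs one insertion per carbenoid and carbon rather than oxygen migration: each carbenoid is captured at −78 °C and any excess decomposes before the complex rearranges, so a product boronate never meets live carbenoid, the electron-rich benzylic group migrates readily, and the pinacol oxygens are tied back in their ring. No protic or magnesium additive is used to speed the first shift, since either would consume 15, and sBuLi and nBuLi are kept below 10 and 11 in amount so that the ring A C–H bonds flanked by two oxygens are not lithiated.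

Step 8
Reactants: 17 2-{(2R,3R)-3-[2-(methoxymethoxy)-4,6-dimethoxyphenyl]-5-methyl-2-(propan-2-yl)hexyl}-4,4,5,5-tetramethyl-1,3,2-dioxaborolane
Product: 18 (2R,3R)-3-[2-(methoxymethoxy)-4,6-dimethoxyphenyl]-5-methyl-2-(propan-2-yl)hexan-1-ol
Conditions: 30% aq H2O2, 2 M aq NaOH, THF, 0 °C → rt
Reagents that add atoms: hydrogen peroxide, OO
Why: in this boronate oxidation hydroperoxide adds to boron and the primary carbon shifts to oxygen, while C3, C4 and the acetal are untouched by aqueous base.

Step 9
Reactants: 18 (2R,3R)-3-[2-(methoxymethoxy)-4,6-dimethoxyphenyl]-5-methyl-2-(propan-2-yl)hexan-1-ol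
Product: 19 (2R,3R)-3-[2-(methoxymethoxy)-4,6-dimethoxyphenyl]-5-methyl-2-(propan-2-yl)hexanal
Conditions: Dess–Martin periodinane, CH2Cl2, 0 °C → rt
Reagents that add atoms: none
Why: Dess–Martin oxidation stops at the aldehyde under nearly neutral conditions, which should not enolise the hindered α-branched C3 or cleave the MOM ether.

Step 10
Reactants: 19 (2R,3R)-3-[2-(methoxymethoxy)-4,6-dimethoxyphenyl]-5-methyl-2-(propan-2-yl)hexanal; 20 1,3,5-trimethoxybenzene
Product: 22 (2R,3R)-3-[2-(methoxymethoxy)-4,6-dimethoxyphenyl]-5-methyl-2-(propan-2-yl)-1-(2,4,6-trimethoxyphenyl)hexan-1-ol (both C1 epimers), via 2,4,6-trimethoxyphenyllithium 21 (not isolated)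
Conditions: 20, nBuLi, THF, 0 °C → rt; then 19, −78 → 0 °C; H2O
Reagents that add atoms: none
Why: directed ortho-lithiation between two methoxy groups followed by 1,2-addition to the aldehyde attaches ring B to C2, low temperature should favour addition over enolisation at C3, and the carbinol configuration does not matter because step 11 passes through the cation.

Step 11
Reactants: 22 (2R,3R)-3-[2-(methoxymethoxy)-4,6-dimethoxyphenyl]-5-methyl-2-(propan-2-yl)-1-(2,4,6-trimethoxyphenyl)hexan-1-ol (both C1 epimers)
Product: 23 (2R,3R,4R)-5,7-dimethoxy-4-(2-methylpropyl)-3-(propan-2-yl)-2-(2,4,6-trimethoxyphenyl)-3,4-dihydro-2H-chromene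
Conditions: p-TsOH·H2O (20 mol %), MeOH (10 equiv), CH2Cl2, 0 °C → rt, short reaction time
Reagents that add atoms: none
Why: in this dehydrative SN1 cycloetherification either carbinol epimer ionises to the same 2,4,6-trimethoxybenzylic cation, which should hold C3–H in the aryl plane (A1,3 strain, which also disfavours E1 loss of that proton), so the ring A oxygen, tethered through C4, reaches C2 only from the face anti to the isopropyl group through a chair with aryl, isopropyl and isobutyl all equatorial, which sets C2 as R (2,3-trans), while methanol takes up the methoxymethyl group as dimethoxymethane and keeps it off the electron-rich rings.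

Step 12
Reactants: 23 (2R,3R,4R)-5,7-dimethoxy-4-(2-methylpropyl)-3-(propan-2-yl)-2-(2,4,6-trimethoxyphenyl)-3,4-dihydro-2H-chromene
Product: 24 (2R,3R,4R)-2-(3,5-diformyl-2,4,6-trimethoxyphenyl)-5,7-dimethoxy-4-(2-methylpropyl)-3-(propan-2-yl)-3,4-dihydro-2H-chromene-6,8-dicarbaldehyde
Conditions: Cl2CHOMe (12 equiv), TiCl4 (12 equiv), CH2Cl2, −78 → 0 °C; ice-water
Reagents that add atoms: dichloromethyl methyl ether, COC(Cl)Cl; water, O
Why: in this Rieche formylation the only free ring positions (C6, C8, C3', C5') each lie between two oxygen substituents and stay nucleophilic enough for a second formyl group per ring, and early formylation of ring B at low temperature lowers its ability to stabilise a C2 cation and so should protect the C2–O1 bond.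

Step 13
Reactants: 24 (2R,3R,4R)-2-(3,5-diformyl-2,4,6-trimethoxyphenyl)-5,7-dimethoxy-4-(2-methylpropyl)-3-(propan-2-yl)-3,4-dihydro-2H-chromene-6,8-dicarbaldehyde
Product: 25 sideroxylonal C
Conditions: BCl3 (1 M in CH2Cl2, excess), CH2Cl2, −78 °C → rt; H2O
Reagents that add atoms: none
Why: in this chelation-assisted ether cleavage each of the five methoxy groups is ortho to a formyl group, so boron bridges the carbonyl and ether oxygens and chloride removes the methyl group by SN2, whereas the secondary C2–O1 bond, next to a ring B now carrying two formyl groups, should resist ionisation and no stereocenter is touched.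

**Compound list**
1 | 2-hydroxy-4,6-dimethoxybenzaldehyde | COc1cc(O)c(C=O)c(OC)c1 | starting material
2 | 2-(methoxymethoxy)-4,6-dimethoxybenzaldehyde | COCOc1cc(OC)cc(OC)c1C=O | intermediate
3 | 1-phenyl-1H-tetrazole-5-thiol | Sc1nnnn1-c1ccccc1 | starting material
4 | 1-bromo-2-methylpropane | CC(C)CBr | starting material
5 | 5-[(2-methylpropyl)sulfanyl]-1-phenyl-1H-tetrazole | CC(C)CSc1nnnn1-c1ccccc1 | intermediate
6 | 5-[(2-methylpropyl)sulfonyl]-1-phenyl-1H-tetrazole | CC(C)CS(=O)(=O)c1nnnn1-c1ccccc1 | intermediate
7 | 1-(methoxymethoxy)-3,5-dimethoxy-2-[(1E)-3-methylbut-1-en-1-yl]benzene | COCOc1cc(OC)cc(OC)c1/C=C/C(C)C | intermediate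
8 | 2-{(1S)-1-[2-(methoxymethoxy)-4,6-dimethoxyphenyl]-3-methylbutyl}-4,4,5,5-tetramethyl-1,3,2-dioxaborolane | CC(C)C[C@H](B1OC(C)(C)C(C)(C)O1)c1c(OCOC)cc(OC)cc1OC | intermediate
9 | 2-methylpropan-1-ol | CC(C)CO | starting material
10 | 2-methylpropyl N,N-diisopropylcarbamate | CC(C)COC(=O)N(C(C)C)C(C)C | intermediate
11 | chloroiodomethane | ClCI | starting material
12 | (S)-1-lithio-2-methylpropyl N,N-diisopropylcarbamate, (−)-sparteine complex (ligand not drawn) | [Li][C@@H](C(C)C)OC(=O)N(C(C)C)C(C)C | intermediate
13 | first boronate complex: lithium pinacolatoborate carrying the (1S)-1-aryl-3-methylbutyl group and the (1S)-1-(diisopropylcarbamoyloxy)-2-methylpropyl group | [Li+].CC(C)C[C@H]([B-]1([C@@H](C(C)C)OC(=O)N(C(C)C)C(C)C)OC(C)(C)C(C)(C)O1)c1c(OCOC)cc(OC)cc1OC | intermediate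
14 | 2-{(3R,4R)-4-[2-(methoxymethoxy)-4,6-dimethoxyphenyl]-2,6-dimethylheptan-3-yl}-4,4,5,5-tetramethyl-1,3,2-dioxaborolane | CC(C)C[C@@H](c1c(OCOC)cc(OC)cc1OC)[C@@H](C(C)C)B1OC(C)(C)C(C)(C)O1 | intermediate
15 | chloromethyllithium | [Li]CCl | intermediate
16 | second boronate complex: lithium B-(chloromethyl) pinacolatoborate of 14 | [Li+].CC(C)C[C@@H](c1c(OCOC)cc(OC)cc1OC)[C@@H](C(C)C)[B-]1(CCl)OC(C)(C)C(C)(C)O1 | intermediate
17 | 2-{(2R,3R)-3-[2-(methoxymethoxy)-4,6-dimethoxyphenyl]-5-methyl-2-(propan-2-yl)hexyl}-4,4,5,5-tetramethyl-1,3,2-dioxaborolane | CC(C)C[C@@H](c1c(OCOC)cc(OC)cc1OC)[C@@H](C(C)C)CB1OC(C)(C)C(C)(C)O1 | intermediate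
18 | (2R,3R)-3-[2-(methoxymethoxy)-4,6-dimethoxyphenyl]-5-methyl-2-(propan-2-yl)hexan-1-ol | CC(C)C[C@@H](c1c(OCOC)cc(OC)cc1OC)[C@@H](C(C)C)CO | intermediate
19 | (2R,3R)-3-[2-(methoxymethoxy)-4,6-dimethoxyphenyl]-5-methyl-2-(propan-2-yl)hexanal | CC(C)C[C@@H](c1c(OCOC)cc(OC)cc1OC)[C@@H](C(C)C)C=O | intermediate
20 | 1,3,5-trimethoxybenzene | COc1cc(OC)cc(OC)c1 | starting material
21 | 2,4,6-trimethoxyphenyllithium | [Li]c1c(OC)cc(OC)cc1OC | intermediate
22 | (2R,3R)-3-[2-(methoxymethoxy)-4,6-dimethoxyphenyl]-5-methyl-2-(propan-2-yl)-1-(2,4,6-trimethoxyphenyl)hexan-1-ol, both C1 epimers | CC(C)C[C@@H](c1c(OCOC)cc(OC)cc1OC)[C@@H](C(C)C)C(O)c1c(OC)cc(OC)cc1OC | intermediate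
23 | (2R,3R,4R)-5,7-dimethoxy-4-(2-methylpropyl)-3-(propan-2-yl)-2-(2,4,6-trimethoxyphenyl)-3,4-dihydro-2H-chromene | CC(C)C[C@H]1c2c(OC)cc(OC)cc2O[C@@H](c2c(OC)cc(OC)cc2OC)[C@@H]1C(C)C | intermediate
24 | (2R,3R,4R)-2-(3,5-diformyl-2,4,6-trimethoxyphenyl)-5,7-dimethoxy-4-(2-methylpropyl)-3-(propan-2-yl)-3,4-dihydro-2H-chromene-6,8-dicarbaldehyde | CC(C)C[C@H]1c2c(OC)c(C=O)c(OC)c(C=O)c2O[C@@H](c2c(OC)c(C=O)c(OC)c(C=O)c2OC)[C@@H]1C(C)C | intermediate
25 | sideroxylonal C, (2R,3R,4R)-2-(3,5-diformyl-2,4,6-trihydroxyphenyl)-5,7-dihydroxy-4-(2-methylpropyl)-3-(propan-2-yl)-3,4-dihydro-2H-chromene-6,8-dicarbaldehyde | CC(C)C[C@H]1c2c(O)c(C=O)c(O)c(C=O)c2O[C@@H](c2c(O)c(C=O)c(O)c(C=O)c2O)[C@@H]1C(C)C | target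

**Step count**
- Total steps: 13.
- Longest linear sequence: 11 (steps 2, 3, 4, 5, 7, 8, 9, 10, 11, 12, 13, counted from 3 or 4).
- From aldehyde 1 the sequence is 10 steps.

**Steps most likely to fail**

Step 7.
- Two hindered partners must meet at boron, so capture of the carbenoid may be slower than its decomposition. The first 1,2-shift may also stall or drift towards oxygen migration in the crowded complex.
- The fallback sets out from 8 and returns at 18. It gives up the carbenoid for an alkenyl nucleophile and lets the substrate set C3.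
- 2-Bromo-3-methylbut-1-ene and tBuLi give 3-methylbut-1-en-2-yllithium F1.
- F1 is coupled with 8 under Zweifel olefination conditions (I2, then NaOMe, THF/MeOH, −78 °C → rt). Boron is replaced with retention at C4, which should give the 1,1-disubstituted alkene F2.
- Hydroboration with 9-BBN places boron on the terminal carbon and gives the B-alkyl-9-borabicyclononane F3.
- In the conformer that keeps C4–H next to the isopropyl group (least A1,2 strain), the aryl group shields one face. Hydrogen should therefore reach C3 from the other face, which gives the (3R) configuration.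
- NaOH/H2O2 then gives 18.

Step 5.
- Hydrocupration of an electron-rich styrene with two ortho substituents may be sluggish. Regiocontrol or facial control may also erode.
- The fallback sets out from 2 and returns at 17.
- NaBH4 in MeOH reduces 2 to [2-(methoxymethoxy)-4,6-dimethoxyphenyl]methanol F4.
- iPr2NC(O)Cl and Et3N convert F4 into the benzylic carbamate F5.
- Lithiation (sBuLi, TMEDA, Et2O, −78 °C), capture by 2-methylpropylboronic acid pinacol ester and warming cause the isobutyl group to shift with loss of carbamate. This gives the racemic benzylic boronate F6.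
- Under the conditions of step 7 the same (S)-carbenoid homologates both enantiomers of F6, so 17 forms beside its C4 epimer F7.
- 17 and F7 are diastereomers and are separated by chromatography, here or as the alcohols, at the cost of half the material.

Step 12.
- TiCl4 may ionise the C2–O1 bond before ring B is deactivated. That would bring epimerisation at C2, proton loss towards C3 or intermolecular arylation. The fourth formylation may also remain incomplete.
- The fallback sets out from 23 and returns at 24. It replaces electrophilic formylation by anionic formylation, under which the benzylic ether cannot ionise.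
- Double directed ortho-lithiation, one site per ring (nBuLi, TMEDA, THF, 0 °C), followed by DMF should give the 6,3'-dialdehyde F8. Any lithiation at C8 instead of C6 converges in the next round.
- LiN(Me)CH2CH2NMe2 adds to both formyl groups and masks them in the flask as the dilithium bis(α-amino alkoxide) F9.
- A second lithiation at the two remaining positions between oxygen substituents (nBuLi), DMF and aqueous acid then give 24.

**Further compounds**
F1 | step 7 | 3-methylbut-1-en-2-yllithium | [Li]C(=C)C(C)C
F2 | step 7 | 1-(methoxymethoxy)-3,5-dimethoxy-2-[(4R)-2,6-dimethyl-3-methylideneheptan-4-yl]benzene | CC(C)C[C@@H](c1c(OCOC)cc(OC)cc1OC)C(=C)C(C)C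
F3 | step 7 | 9-{(2R,3R)-3-[2-(methoxymethoxy)-4,6-dimethoxyphenyl]-5-methyl-2-(propan-2-yl)hexyl}-9-borabicyclo[3.3.1]nonane | CC(C)C[C@@H](c1c(OCOC)cc(OC)cc1OC)[C@@H](C(C)C)CB1C2CCCC1CCC2
F4 | step 5 | [2-(methoxymethoxy)-4,6-dimethoxyphenyl]methanol | COCOc1cc(OC)cc(OC)c1CO
F5 | step 5 | [2-(methoxymethoxy)-4,6-dimethoxyphenyl]methyl N,N-diisopropylcarbamate | COCOc1cc(OC)cc(OC)c1COC(=O)N(C(C)C)C(C)C
F6 | step 5 | racemic 2-{1-[2-(methoxymethoxy)-4,6-dimethoxyphenyl]-3-methylbutyl}-4,4,5,5-tetramethyl-1,3,2-dioxaborolane | CC(C)CC(B1OC(C)(C)C(C)(C)O1)c1c(OCOC)cc(OC)cc1OC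
F7 | step 5 | 2-{(2R,3S)-3-[2-(methoxymethoxy)-4,6-dimethoxyphenyl]-5-methyl-2-(propan-2-yl)hexyl}-4,4,5,5-tetramethyl-1,3,2-dioxaborolane | CC(C)C[C@H](c1c(OCOC)cc(OC)cc1OC)[C@@H](C(C)C)CB1OC(C)(C)C(C)(C)O1
F8 | step 12 | (2R,3R,4R)-2-(3-formyl-2,4,6-trimethoxyphenyl)-5,7-dimethoxy-4-(2-methylpropyl)-3-(propan-2-yl)-3,4-dihydro-2H-chromene-6-carbaldehyde | CC(C)C[C@H]1c2c(OC)c(C=O)c(OC)cc2O[C@@H](c2c(OC)c(C=O)c(OC)cc2OC)[C@@H]1C(C)C
F9 | step 12 | dilithium bis(α-amino alkoxide) of F8 with N,N,N'-trimethylethylenediamine | [Li+].[Li+].CC(C)C[C@H]1c2c(OC)c(C([O-])N(C)CCN(C)C)c(OC)cc2O[C@@H](c2c(OC)c(C([O-])N(C)CCN(C)C)c(OC)cc2OC)[C@@H]1C(C)C
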